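**Retrosynthetic overview**

1. Skeleton numbering: ring A = C1–C5 and C10, ring B = C5–C10, and β is the face of the C10 methyl. The C3 angelate and C4 acetate come off to the 3β,4α-diol; this goes back through a C3 ketone and an α-face dihydroxylation to a C3=C4 methyl alkene, and from there through an enol triflate to a C4 ketone. The C7 isopropylidene comes from an aldol condensation of the C8 ketone with acetone.
2. The strategy rests on a carbonyl at C4 beside the ring-fusion C5–H, a carbonyl at C8 in ring B and the methyl-bearing quaternary C10. This is the pattern left when a vinyl ketone (C4(=O)–C5=C6) adds to a 2-silyloxydiene (C7=C8(OSi)–C9=C10(CH3)).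
3. Key disconnection: intramolecular Diels–Alder across C5–C10 and C6–C7 of an acyclic trienone tethered through C1–C3. Rings A and B form together in this one step under a chiral oxazaborolidinium catalyst, and C5 is then equilibrated to the trans fusion.
4. The trienone is built linearly from 5-hexyn-1-ol: carboalumination–iodination (C10 methyl, E alkene), oxidation, Weinreb amide, Stille coupling with an acetyl equivalent (C7, C8), kinetic silyl dienol ether, vinyl Grignard (C5, C6).
5. No ring is formed after the cycloaddition. The C8 silyl enol ether serves as the ketone protecting group until C4 has been methylated, so no ketal is needed.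

Key step: step 7

The hand of the oxazaborolidinium catalyst derived from α,α-diphenylprolinol is chosen to deliver the 10R adduct through the endo transition state.

**Route**

Step 1
Reactants: 1 hex-5-yn-1-ol
Product: 3 (E)-6-iodo-5-methylhex-5-en-1-ol, via alkenylalane 2 (not isolated)
Conditions: AlMe3 (3 equiv), Cp2ZrCl2 (0.25 equiv), CH2Cl2, 0 → 23 °C; then I2, THF, −30 → 0 °C
Reagents that add atoms: trimethylaluminium C[Al](C)C; iodine II
Why: Zirconium-catalysed Negishi carboalumination adds CH3 and Al syn across the terminal alkyne with Al at the terminus (the hydroxyl is carried as its aluminium alkoxide), and iodinolysis with retention should give the E vinyl iodide.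

Step 2
Reactants: 3 (E)-6-iodo-5-methylhex-5-en-1-ol
Product: 5 (E)-6-iodo-5-methylhex-5-enoic acid, via aldehyde 4 (not isolated)
Conditions: TEMPO (20 mol %), PhI(OAc)2 (2.2 equiv), MeCN/H2O 1:1, 23 °C
Reagents that add atoms: water O
Why: TEMPO/PhI(OAc)2 oxidation in aqueous acetonitrile takes the primary alcohol through the aldehyde hydrate to the acid and leaves the vinyl iodide alone.

Step 3
Reactants: 5 (E)-6-iodo-5-methylhex-5-enoic acid; 6 N,O-dimethylhydroxylamine hydrochloride
Product: 7 (E)-6-iodo-N-methoxy-N,5-dimethylhex-5-enamide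
Conditions: EDC·HCl, N-methylmorpholine, CH2Cl2, 0 → 23 °C
Reagents that add atoms: none
Why: Carbodiimide amide coupling gives the Weinreb amide, a latent ketone that survives the Stille coupling and the enolisation that follow.

Step 4
Reactants: 7 (E)-6-iodo-N-methoxy-N,5-dimethylhex-5-enamide; 8 tributyl(1-ethoxyvinyl)stannane
Product: 10 (E)-N-methoxy-N,5-dimethyl-7-oxooct-5-enamide, via ethoxydiene 9 (not isolated)
Conditions: PdCl2(PPh3)2 (5 mol %), DMF, 70 °C; then 1 M HCl, THF, 0 °C
Reagents that add atoms: water O
Why: Stille coupling proceeds with retention of alkene geometry, and the 1-ethoxyvinyl group is an acetyl equivalent, so mild acid hydrolysis of the enol ether should give the E methyl enone.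

Step 5
Reactants: 10 (E)-N-methoxy-N,5-dimethyl-7-oxooct-5-enamide
Product: 12 (E)-N-methoxy-N,5-dimethyl-7-(triisopropylsilyloxy)octa-5,7-dienamide, via lithium dienolate 11 (not isolated)
Conditions: LDA (1.1 equiv), THF, −78 °C; then i-Pr3SiOTf, −78 → 0 °C; Et3N-buffered work-up
Reagents that add atoms: triisopropylsilyl triflate CC(C)[Si](OS(=O)(=O)C(F)(F)F)(C(C)C)C(C)C
Why: Kinetic deprotonation of an enone by LDA at −78 °C takes place at the α′ methyl group (the ketone is far more acidic than the amide), and O-silylation of the cross-conjugated enolate gives the 2-silyloxydiene with the E trisubstituted alkene unchanged.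

Step 6
Reactants: 12 (E)-N-methoxy-N,5-dimethyl-7-(triisopropylsilyloxy)octa-5,7-dienamide; 13 vinylmagnesium bromide
Product: 15 (E)-7-methyl-9-(triisopropylsilyloxy)deca-1,7,9-trien-3-one, via magnesium hemiaminal 14 (not isolated)
Conditions: THF, −78 → −20 °C; inverse quench into cold aq. KHSO4/Et2O, NaHCO3 wash; kept at or below 0 °C and used at once
Reagents that add atoms: none
Why: Weinreb ketone synthesis, in which the chelated tetrahedral intermediate stops at monoaddition and collapses to the vinyl ketone only on work-up; the inverse acidic quench keeps the liberated MeNHOMe protonated so that it does not add to the enone, and cold handling avoids uncatalysed cyclisation.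

Step 7
Reactants: 15 (E)-7-methyl-9-(triisopropylsilyloxy)deca-1,7,9-trien-3-one
Product: 16 cis-fused adduct, (5S,10R)-10-methyl-8-(triisopropylsilyloxy)decal-8-en-4-one (C5–H and C10–CH3 both β; (4aR,8aS)-4a-methyl-6-(triisopropylsilyloxy)-3,4,4a,7,8,8a-hexahydronaphthalen-1(2H)-one)
Conditions: 3,3-diphenyl-1-(2-methylphenyl)-oxazaborolidinium bis(trifluoromethylsulfonyl)amide [from α,α-diphenylprolinol, (2-MeC6H4BO)3 and HNTf2] (20 mol %, enantiomer that gives the drawn configuration), CH2Cl2, −78 °C; Et3N quench; Et3N-deactivated silica
Reagents that add atoms: none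
Why: Proposed new method: the N-protonated oxazaborolidine binds the C4 carbonyl oxygen and lowers the LUMO of the C5=C6 vinyl ketone, and the 2-silyloxydiene then adds in a concerted but asynchronous [4+2] in which the C6–C7 bond (enone β-carbon to the nucleophilic diene CH2) runs ahead of C5–C10, the closest known reactions being the achiral Lewis-acid-promoted intramolecular Diels–Alder of deca-1,7,9-trien-3-ones and the oxazaborolidinium-catalysed intermolecular Diels–Alder of vinyl ketones with 2-silyloxybutadienes. Ring B (C5 to C10) closes as the cyclohexene of the cycloaddition and ring A (C4, C3, C2, C1, C10, C5) closes through the C5–C10 bond, the tether C1–C4 with its catalyst-bound carbonyl lying endo under the diene, which gives the cis fusion. The configuration at C5 is set by the catalyst, whose aryl group covers one face of the bound enone, and that at the quaternary C10 follows from this facial choice combined with the endo geometry and the E configuration of C9=C10 (tether outside, methyl inside). Regiochemistry is fixed by the tether and coincides with the electronically preferred para orientation of the silyloxy and acyl groups. The step needs facial and endo selectivity together, because an exo adduct formed on the same enone face carries the opposite configuration at C10; the endo preference of a Lewis-acid-bound carbonyl should secure this, and any trans-fused kinetic adduct is removed by chromatography before step 8. The triisopropylsilyl group is chosen so that the dienol ether survives the acidic catalyst, and −78 °C suppresses the uncatalysed racemic cyclisation.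

Step 8
Reactants: 16 cis-fused adduct
Product: 17 trans-fused adduct, (5R,10R)-10-methyl-8-(triisopropylsilyloxy)decal-8-en-4-one (5α-H, 10β-CH3; (4aR,8aR)-4a-methyl-6-(triisopropylsilyloxy)-3,4,4a,7,8,8a-hexahydronaphthalen-1(2H)-one)
Conditions: DBU, toluene, 80 °C; chromatographic separation, recovered 16 resubmitted
Reagents that add atoms: none
Why: Thermodynamic epimerisation by reversible enolisation of the C4 ketone toward C5 should favour the trans-fused isomer (the axial methyl meets no syn-axial hydrogen at the sp2 carbon C4, while the cis isomer keeps an axial ring bond), though only moderately because of the angular methyl, which is why the cis isomer is recycled; C10 is not touched.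

Step 9
Reactants: 17 trans-fused adduct
Product: 19 (5R,10R)-10-methyl-8-(triisopropylsilyloxy)decala-3,8-dien-4-yl triflate, via potassium enolate 18 (not isolated)
Conditions: KN(SiMe3)2, THF, −78 °C; then PhNTf2, −78 → 0 °C
Reagents that add atoms: N-phenylbis(trifluoromethanesulfonimide) O=S(=O)(N(c1ccccc1)S(=O)(=O)C(F)(F)F)C(F)(F)F
Why: Kinetic deprotonation by the hindered amide base occurs at the C3 methylene and not at the tertiary C5–H, so C5 is not disturbed, and O-triflation gives the C3=C4 enol triflate while the C8 silyl enol ether protects the second ketone.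

Step 10
Reactants: 19 enol triflate
Product: 20 (5α-H,10β)-4,10-dimethyl-8-(triisopropylsilyloxy)decala-3,8-diene
Conditions: MeMgBr, Fe(acac)3 (5 mol %), THF/NMP, −30 → 0 °C
Reagents that add atoms: methylmagnesium bromide C[Mg]Br
Why: Iron-catalysed Kumada-type cross-coupling of an alkenyl triflate with a methyl Grignard reagent replaces OTf by CH3 with the alkene position kept, and the silyl enol ether is inert to the Grignard reagent.

Step 11
Reactants: 20 silyloxydiene
Product: 21 (5α-H,10β)-4,10-dimethyldecal-3-en-8-one
Conditions: Bu4NF, AcOH, THF, 0 °C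
Reagents that add atoms: none
Why: Fluoride cleaves the Si–O bond and the buffered enolate is protonated at C9 to give the C8 ketone; no stereocentre is involved and the C3=C4 alkene is not affected.

Step 12
Reactants: 21 (5α-H,10β)-4,10-dimethyldecal-3-en-8-one; 22 acetone
Product: 25 7β-(2-hydroxypropan-2-yl)-4,10-dimethyl-5α-H-decal-3-en-8-one, via lithium enolate 23 (not isolated), via zinc enolate 24 (not isolated)
Conditions: LDA, THF, −78 °C; ZnCl2, −78 → −40 °C; then acetone; aq. NH4Cl
Reagents that add atoms: none
Why: Directed aldol addition, in which LDA removes a C7 proton (C9 is neopentyl, next to the quaternary C10) and transmetallation to zinc suppresses proton transfer from acetone and retro-aldol; the side chain should settle equatorial (β) at C7, a centre that is removed in step 13.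

Step 13
Reactants: 25 aldol adduct
Product: 27 (5α-H,10β)-4,10-dimethyl-7-(propan-2-ylidene)decal-3-en-8-one, via tertiary mesylate 26 (not isolated)
Conditions: MsCl, Et3N, CH2Cl2, 0 °C; then DBU, 23 °C
Reagents that add atoms: none
Why: Mesylation of the tertiary alcohol through sulfene is followed by E1cB elimination, and DBU equilibrates any isopropenyl isomer to the conjugated tetrasubstituted alkylidene ketone.

Step 14
Reactants: 27 dienone
Product: 28 3α,4α-dihydroxy-4β,10β-dimethyl-7-(propan-2-ylidene)-5α-H-decalin-8-one
Conditions: OsO4 (2 mol %), NMO, acetone/H2O 4:1, 23 °C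
Reagents that add atoms: osmium tetroxide O=[Os](=O)(=O)=O (catalytic oxygen carrier); N-methylmorpholine N-oxide C[N+]1([O-])CCOCC1; water O
Why: Upjohn dihydroxylation adds both oxygens syn to the electron-rich trisubstituted C3=C4 bond (the tetrasubstituted enone alkene is inert) from the α face, anti to the axial C10 methyl that lies 1,3 to C4, which sets C4 (oxygen α, methyl β) and puts the C3 oxygen α for the time being.

Step 15
Reactants: 28 cis-diol
Product: 29 4α-hydroxy-4β,10β-dimethyl-7-(propan-2-ylidene)-5α-H-decalin-3,8-dione
Conditions: SO3·pyridine, DMSO, Et3N, CH2Cl2, 0 °C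
Reagents that add atoms: none
Why: Parikh–Doering oxidation converts the secondary C3 alcohol to the ketone without glycol cleavage, and the tertiary C4 alcohol cannot be oxidised.

Step 16
Reactants: 29 hydroxy dione
Product: 30 3β,4α-dihydroxy-4β,10β-dimethyl-7-(propan-2-ylidene)-5α-H-decalin-8-one
Conditions: NaBH4, MeOH/CH2Cl2, −78 °C
Reagents that add atoms: none
Why: Borohydride reduction at low temperature attacks the saturated α-hydroxy ketone much faster than the hindered cross-conjugated enone, and axial hydride delivery from the α face (equatorial approach is blocked by the axial C4 methyl) should give the equatorial 3β alcohol, trans to the C4 oxygen.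

Step 17
Reactants: 30 trans-diol; 31 angelic acid
Product: 33 3β-angeloyloxy-4α-hydroxy-4β,10β-dimethyl-7-(propan-2-ylidene)-5α-H-decalin-8-one, via mixed anhydride 32 (not isolated)
Conditions: 31, 2,4,6-trichlorobenzoyl chloride, Et3N, toluene, 23 °C; then 30, 75 °C (no DMAP)
Reagents that add atoms: none
Why: Yamaguchi esterification acylates only the secondary C3 hydroxyl, with retention at C3, and without a nucleophilic catalyst it preserves the Z geometry of the angelate.

Step 18
Reactants: 33 mono-angelate
Product: 34 target, (3S,4S,5R,10R)-4-acetoxy-3-angeloyloxy-4,10-dimethyl-7-(propan-2-ylidene)decalin-8-one (skeleton numbering)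
Conditions: Ac2O, DMAP, Et3N, CH2Cl2, 23 → 40 °C
Reagents that add atoms: acetic anhydride CC(=O)OC(C)=O
Why: DMAP-catalysed (Steglich-type) acetylation esterifies the remaining tertiary hydroxyl on oxygen, so the C4 configuration is retained.

**Compound list**

1 | hex-5-yn-1-ol | C#CCCCCO | starting material
2 | alkenylalane: dimethylaluminium alkoxide of (E)-6-(dimethylalumanyl)-5-methylhex-5-en-1-ol | C[Al](C)OCCCC/C(C)=C/[Al](C)C | intermediate (not isolated)
3 | (E)-6-iodo-5-methylhex-5-en-1-ol | OCCCC/C(C)=C/I | intermediate
4 | (E)-6-iodo-5-methylhex-5-enal | O=CCCC/C(C)=C/I | intermediate (not isolated)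
5 | (E)-6-iodo-5-methylhex-5-enoic acid | OC(=O)CCC/C(C)=C/I | intermediate
6 | N,O-dimethylhydroxylamine hydrochloride | CNOC.Cl | starting material
7 | (E)-6-iodo-N-methoxy-N,5-dimethylhex-5-enamide | CON(C)C(=O)CCC/C(C)=C/I | intermediate
8 | tributyl(1-ethoxyvinyl)stannane | CCCC[Sn](CCCC)(CCCC)C(=C)OCC | starting material
9 | (E)-7-ethoxy-N-methoxy-N,5-dimethylocta-5,7-dienamide | CON(C)C(=O)CCC/C(C)=C/C(=C)OCC | intermediate (not isolated)
10 | (E)-N-methoxy-N,5-dimethyl-7-oxooct-5-enamide | CON(C)C(=O)CCC/C(C)=C/C(C)=O | intermediate
11 | lithium dienolate of 10 (cross-conjugated) | CON(C)C(=O)CCC/C(C)=C/C(=C)O[Li] | intermediate (not isolated)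
12 | (E)-N-methoxy-N,5-dimethyl-7-(triisopropylsilyloxy)octa-5,7-dienamide | CON(C)C(=O)CCC/C(C)=C/C(=C)O[Si](C(C)C)(C(C)C)C(C)C | intermediate
13 | vinylmagnesium bromide | C=C[Mg]Br | starting material
14 | bromomagnesium hemiaminal (tetrahedral adduct of 12 and 13) | C=CC(O[Mg]Br)(CCC/C(C)=C/C(=C)O[Si](C(C)C)(C(C)C)C(C)C)N(C)OC | intermediate (not isolated)
15 | (E)-7-methyl-9-(triisopropylsilyloxy)deca-1,7,9-trien-3-one | C=CC(=O)CCC/C(C)=C/C(=C)O[Si](C(C)C)(C(C)C)C(C)C | intermediate (key-step precursor)
16 | cis-fused adduct, (5S,10R)-10-methyl-8-(triisopropylsilyloxy)decal-8-en-4-one | O=C1CCC[C@]2(C)C=C(O[Si](C(C)C)(C(C)C)C(C)C)CC[C@H]12 | intermediate (key-step product)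
17 | trans-fused adduct, (5R,10R)-10-methyl-8-(triisopropylsilyloxy)decal-8-en-4-one | O=C1CCC[C@]2(C)C=C(O[Si](C(C)C)(C(C)C)C(C)C)CC[C@@H]12 | intermediate
18 | potassium C3=C4 enolate of 17 | [K]OC1=CCC[C@]2(C)C=C(O[Si](C(C)C)(C(C)C)C(C)C)CC[C@@H]12 | intermediate (not isolated)
19 | (5R,10R)-10-methyl-8-(triisopropylsilyloxy)decala-3,8-dien-4-yl triflate | O=S(=O)(OC1=CCC[C@]2(C)C=C(O[Si](C(C)C)(C(C)C)C(C)C)CC[C@@H]12)C(F)(F)F | intermediate
20 | (5α-H,10β)-4,10-dimethyl-8-(triisopropylsilyloxy)decala-3,8-diene | CC1=CCC[C@]2(C)C=C(O[Si](C(C)C)(C(C)C)C(C)C)CC[C@@H]12 | intermediate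
21 | (5α-H,10β)-4,10-dimethyldecal-3-en-8-one | CC1=CCC[C@]2(C)CC(=O)CC[C@@H]12 | intermediate
22 | acetone | CC(C)=O | starting material
23 | lithium C7=C8 enolate of 21 | CC1=CCC[C@]2(C)CC(O[Li])=CC[C@@H]12 | intermediate (not isolated)
24 | chlorozinc C7=C8 enolate of 21 | CC1=CCC[C@]2(C)CC(O[Zn]Cl)=CC[C@@H]12 | intermediate (not isolated)
25 | 7β-(2-hydroxypropan-2-yl)-4,10-dimethyl-5α-H-decal-3-en-8-one | CC1=CCC[C@]2(C)CC(=O)[C@@H](C(C)(C)O)C[C@@H]12 | intermediate
26 | tertiary mesylate of 25 | CC1=CCC[C@]2(C)CC(=O)[C@@H](C(C)(C)OS(C)(=O)=O)C[C@@H]12 | intermediate (not isolated)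
27 | (5α-H,10β)-4,10-dimethyl-7-(propan-2-ylidene)decal-3-en-8-one | CC1=CCC[C@]2(C)CC(=O)C(=C(C)C)C[C@@H]12 | intermediate
28 | 3α,4α-dihydroxy-4β,10β-dimethyl-7-(propan-2-ylidene)-5α-H-decalin-8-one | O[C@@H]1CC[C@]2(C)CC(=O)C(=C(C)C)C[C@H]2[C@]1(C)O | intermediate
29 | 4α-hydroxy-4β,10β-dimethyl-7-(propan-2-ylidene)-5α-H-decalin-3,8-dione | O=C1CC[C@]2(C)CC(=O)C(=C(C)C)C[C@H]2[C@]1(C)O | intermediate
30 | 3β,4α-dihydroxy-4β,10β-dimethyl-7-(propan-2-ylidene)-5α-H-decalin-8-one | O[C@H]1CC[C@]2(C)CC(=O)C(=C(C)C)C[C@H]2[C@]1(C)O | intermediate
31 | angelic acid, (Z)-2-methylbut-2-enoic acid | C/C=C(/C)C(=O)O | starting material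
32 | angelic 2,4,6-trichlorobenzoic mixed anhydride | C/C=C(/C)C(=O)OC(=O)c1c(Cl)cc(Cl)cc1Cl | intermediate (not isolated)
33 | 3β-angeloyloxy-4α-hydroxy-4β,10β-dimethyl-7-(propan-2-ylidene)-5α-H-decalin-8-one | C/C=C(/C)C(=O)O[C@H]1CC[C@]2(C)CC(=O)C(=C(C)C)C[C@H]2[C@]1(C)O | intermediate
34 | CNP0141494.1, (3S,4S,5R,10R)-4-acetoxy-3-angeloyloxy-4,10-dimethyl-7-(propan-2-ylidene)decalin-8-one | C/C=C(/C)C(=O)O[C@H]1CC[C@]2(C)CC(=O)C(=C(C)C)C[C@H]2[C@]1(C)OC(C)=O | target

**Step count and risks**

Total step count: 18. Longest linear sequence: 18 steps, from hex-5-yn-1-ol (1) to 34; the route is fully linear.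

Steps most likely to fail:

1. Step 7 (labelled step). The catalyst may discriminate the enone faces poorly when the ketone sits in the tether, endo/exo leakage may lower the optical purity at C10, and the acidic catalyst may protodesilylate the dienol ether before cyclisation. Fallback by known chemistry, setting out from 15: cyclisation with Me2AlCl in CH2Cl2 at −78 °C, a Lewis-acid-promoted intramolecular Diels–Alder of the known decatrienone type, should give the racemic cis-fused adduct F1. Equilibration with DBU as in step 8 should give the racemic trans-fused adduct F2. Its enantiomers are separated by preparative chromatography on a chiral stationary phase (amylose or cellulose carbamate), and the (5R,10R) enantiomer is 17, where the route is rejoined.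

2. Step 8. The thermodynamic bias toward the trans fusion may be too small, because the angular methyl destabilises both fusions, so the equilibration would need many recycles. Fallback, setting out from 12: addition of ethynylmagnesium bromide in place of 13 should give the dienynone (E)-7-methyl-9-(triisopropylsilyloxy)deca-7,9-dien-1-yn-3-one F3. Its cycloaddition under the conditions established for step 7, with catalyst of the appropriate handedness for this substrate, forms the same two bonds but creates only the C10 stereocentre, and should give 10β-methyl-8-(triisopropylsilyloxy)decala-5,8-dien-4-one F4. Hydrogenation of the conjugated C5=C6 bond (H2, 1 atm, palladium on carbon, EtOAc) from the α face, anti to the angular methyl, with the hindered silyl enol ether left intact, sets the 5α hydrogen kinetically and gives 17, where the route is rejoined.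

3. Step 18. Acylation of the hindered tertiary hydroxyl may be slow, and forcing conditions may cause acyl migration between O3 and O4 or Z to E isomerisation of the angelate. Fallback, setting out from 30, reverses the order of the two esterifications. Selective silylation of the secondary hydroxyl (Et3SiCl, imidazole, DMF) should give the 3β-triethylsilyl ether F5. The tertiary hydroxyl is then acetylated under forcing conditions that no longer endanger an angelate (Ac2O, DMAP, Et3N, 60 °C) to give the silyl ether acetate F6. Desilylation with HF·pyridine in THF should give the 3β-hydroxy 4α-acetate F7, which is angeloylated under the Yamaguchi conditions of step 17 to give 34.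

Further compounds
F1 | step 7 | racemic cis-fused 10-methyl-8-(triisopropylsilyloxy)decal-8-en-4-one (both enantiomers) | O=C1CCC[C@]2(C)C=C(O[Si](C(C)C)(C(C)C)C(C)C)CC[C@H]12.O=C1CCC[C@@]2(C)C=C(O[Si](C(C)C)(C(C)C)C(C)C)CC[C@@H]12
F2 | step 7 | racemic trans-fused 10-methyl-8-(triisopropylsilyloxy)decal-8-en-4-one (both enantiomers) | O=C1CCC[C@]2(C)C=C(O[Si](C(C)C)(C(C)C)C(C)C)CC[C@@H]12.O=C1CCC[C@@]2(C)C=C(O[Si](C(C)C)(C(C)C)C(C)C)CC[C@H]12
F3 | step 8 | (E)-7-methyl-9-(triisopropylsilyloxy)deca-7,9-dien-1-yn-3-one | C#CC(=O)CCC/C(C)=C/C(=C)O[Si](C(C)C)(C(C)C)C(C)C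
F4 | step 8 | (10R)-10-methyl-8-(triisopropylsilyloxy)decala-5,8-dien-4-one | O=C1CCC[C@]2(C)C=C(O[Si](C(C)C)(C(C)C)C(C)C)CC=C12
F5 | step 18 | 4α-hydroxy-4β,10β-dimethyl-7-(propan-2-ylidene)-3β-(triethylsilyloxy)-5α-H-decalin-8-one | CC[Si](CC)(CC)O[C@H]1CC[C@]2(C)CC(=O)C(=C(C)C)C[C@H]2[C@]1(C)O
F6 | step 18 | 4α-acetoxy-4β,10β-dimethyl-7-(propan-2-ylidene)-3β-(triethylsilyloxy)-5α-H-decalin-8-one | CC[Si](CC)(CC)O[C@H]1CC[C@]2(C)CC(=O)C(=C(C)C)C[C@H]2[C@]1(C)OC(C)=O
F7 | step 18 | 4α-acetoxy-3β-hydroxy-4β,10β-dimethyl-7-(propan-2-ylidene)-5α-H-decalin-8-one | O[C@H]1CC[C@]2(C)CC(=O)C(=C(C)C)C[C@H]2[C@]1(C)OC(C)=O
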